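(The readings were computed from invented constants; scatter was added.)

Late in this flask, near 3.0 d, one reading of isomer of the product should give you an estimate of target and starting material, so this is what I leave you at the bench.

| flask | starting material | free catalyst | impurity | remark | time |
|---|---|---|---|---|---|
| noon | 2.1 M | 7.8 mM | 4.1 mM | run made earlier |  |
| dawn | 2.1 M | 7.8 mM | 6.4 mM | run made earlier |  |
| flask | 2.1 M | 7.8 mM | 2.9 mM |  | 3.0 d |

| run | time / h | isomer of the product / % | target / % | starting material / % |
|---|---|---|---|---|
| noon | 20.0 | 9.1 | 10.5 | 77.2 |
| noon | 25.0 | 14.2 | 12.4 | 76.5 |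
| noon | 30.0 | 11.9 | 11.5 | 73.9 |
| noon | 40.0 | 17.4 | 11.9 | 69.7 |
| dawn | 20.0 | 8.3 | 12.6 | 81.1 |
| dawn | 25.0 | 6.1 | 13.3 | 79.6 |
| dawn | 30.0 | 10.0 | 10.7 | 80.1 |
| dawn | 40.0 | 12.6 | 12.4 | 74.5 |

(standard deviation of a reading: 1 percentage point)

* time, not beyond 3.0 d, at which the flask holds most isomer of the product
* the amount of isomer of the product, in percent of the starting material charged, at that time



In both runs the target readings stay between 10.5 % and 13.3 %, while isomer reads higher at the last reading than at the first . I read that as a pre-equilibrium. When the forward and back rates of starting material ⇌ target are equal, dividing one by the other removes time. What remains is the pair ratio, [target]/[starting material], here 0.156, pooled from all the readings. So subtract isomer from the charge, and target is ratio/(1 + ratio) of what remains. Keep the flask closed and isothermal, since that is how the ratio was read.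

The forecast gives 33 % at 3 d, noting “No loss of isomer is visible”. At that isomer my rule puts target at 9.04 %.

The flask gives 23.5 % at 3.00 d.

    isomer of the product ⇌ starting material (k = 9.77 × 10⁻⁵ min⁻¹)
    target + free catalyst ⇌ isomer of the product + free catalyst, rate k2*[free catalyst]*[target] forward; the back reaction follows from the equilibrium constant (K = 2.46, k = 0.178 M⁻¹ min⁻¹)
    free catalyst + impurity → spent catalyst (k = 23.5 M⁻¹ min⁻¹)
    starting material + free catalyst ⇌ target + free catalyst, rate k4*[starting material]*[free catalyst] forward; the back reaction follows from the equilibrium constant (K = 0.162, k = 0.482 M⁻¹ min⁻¹)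

In this flask impurity is down to 0 % by 0.300 d, with free catalyst at 62.8 % and spent catalyst at 37.2 % of the catalyst charged, and target at 12.7 %. At 3.00 d starting material and target relax by their step alone with a half-life of 0.682 h, faster than the 3.52 d of isomer and starting material by their direct step alone, while isomer creeps from 18.2 % at 1.50 d to 23.5 % at 3.00 d. For this flask at 3.00 d the ratio now gives 10.3 % target, and the flask holds 10.6 %. In the neighbour charged with 0.0047 M free catalyst, isomer ends at 18.4 %, so the ratio gives 11.0 % target; the computed value is 11.2 %.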